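The numbers in the tables were computed for an exercise, noise included.

The constants of these steps are hidden, so I start from a case that needs none of them.

| flask | substrate | reagent | temperature | remark | time |
|---|---|---|---|---|---|
| south-west | 0.40 M | 0.95 equiv | 60 °C | run made earlier |  |
| dusk | 0.80 M | 0.950 equiv | 60 °C |  | 10 min |
| midnight | 0.80 M | 0.950 equiv | 40 °C |  | 10 min |
| winter | 0.80 M | 0.950 equiv |  | at 40 °C until 8.0 min, from then on at 80 °C | 10 min |
| dawn | 0.80 M | 0.950 equiv | 80 °C |  | 10 min |

south-west run (percent of the substrate charged)

| time / min | double product / % |
|---|---|
| 0.417 | 0 |
| 1.00 | 2.1 |
| 2.00 | 4.5 |
| 3.00 | 8.7 |

(scatter of a reading: 0.3 percentage points)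

- reactions considered so far: substrate + reagent -> single product + by-product; reagent + single product <-> double product + by-product
- the earlier runs do not show what temperature does; that part of a forecast is a guess

- which flask leads in amount of double product, in percent of the substrate charged ("all alike" within 1.5 percentage points) (dusk / midnight / winter / dawn / all alike)
- how much double product is there at the end, in percent of the substrate charged: dusk
- how much double product is there at the end, in percent of the substrate charged: midnight
- how much double product is there at the end, in percent of the substrate charged: winter
- how much double product is there at the end, in percent of the substrate charged: dawn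

How much double product does pure chance give? I treat the substrate as having two equal places. With reagent at 0.950 equiv, a place is taken with chance 47.5%, so both places of one substrate are taken with chance 22.6%. I call this the chance share, the statistical distribution, and it is the zero of my scale.

Does 10 min at 60 °C get there? The south-west run read 8.7% at 3.00 min, which is 38.5% of the chance share. Each step joins one reagent to one partner, so at equal equivalents and equal temperature, equal [substrate]·time gives equal percentages. Dusk has 6.67 times the south-west value, so I put dusk near the chance share.

Does the double product stay there? The reverse step returns reagent and single product, and substrate can take that reagent in a step with no way back. Added up, double product + substrate gives two single product. So I take double product as the kinetic product, and I expect the chance share to mark a crest rather than a resting point.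

A hot flask should therefore reach its crest early and then fall, while a cold one arrives late. The size of both effects is a guess. I reckon dusk first, winter next, and midnight and dawn below it.

The forecast gives dusk 20.5%, midnight 11.5%, winter 20% and dawn 22%, and, unlike my reckoning, says “Dawn leads, narrowly.”

The flasks give dusk 22.2%, midnight 15.9%, winter 18.1% and dawn 10.1%, so dusk leads.

    substrate + reagent → single product + by-product (k = 1.60 L mol⁻¹ min⁻¹, Ea = 49.0 kJ mol⁻¹)
    reagent + single product ⇌ double product + by-product (K = 2.70, k = 1.70 L mol⁻¹ min⁻¹, Ea = 54.0 kJ mol⁻¹, ΔH = −45.0 kJ mol⁻¹)
    (constants at 80 °C)

Dawn stands at about half of the chance share. The reverse step is a part of the reason: with it taken away, dawn ends at 29.7% instead of 10.1%. What the temperature does to the path from substrate + reagent to single product + by-product is another part: dawn minus midnight is −5.7 percentage points, and with that effect taken away it is 7.1 points. For dusk's neighbour with 1.60 equiv of reagent, the chance share is 64.0%, and that flask holds 47.3% at 10.0 min, which is 73.9% of its share.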